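## Retrosynthetic overview
1. Target ⇒ benzylic tetralol (dehydration can only give C3=C4) ⇒ α-methylation and reduction of trans-4-aryl-3-methyl-1-tetralone.
2. Tetralone ⇒ its spiro-1,3-dithiane ⇒ intramolecular Friedel–Crafts alkylation forming C1–C8a, in which the C2 methyl centre sets C1 trans.
3. Cyclisation precursor ⇒ arylmagnesium bromide + α-methyl aldehyde ⇒ γ-keto ester ⇒ Pd-catalysed acylation of a β-zincio ester with 3,4-dimethoxybenzoyl chloride.
4. β-Zincio ester ⇒ methyl (R)-3-hydroxy-2-methylpropanoate ⇒ ene-reductase reduction of methyl 2-(hydroxymethyl)acrylate, which sets C2.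
5. Ring order: both arenes are bought. The temporary dithiane ring is made first (step 4), carbocycle ring B second (step 8), and the dithiane is opened again in step 9.

Assumption: the target is the (1R,2S) isomer with the aryl group and C2 methyl trans. Locants C1–C8a are those of its 1,2-dihydronaphthalene core, ring A is the fused dimethoxybenzene ring and ring B the new carbocycle. Compound 10, LiN(iPr)2 and the enzymes are bought.

## Route

Step 1
Reactants: 1 methyl 2-(hydroxymethyl)acrylate
Product: 2 methyl (R)-3-hydroxy-2-methylpropanoate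
Conditions: ene-reductase (flavin-dependent Old Yellow Enzyme family, e.g. XenA or YqjM), NAD+ (cat.), formate dehydrogenase, HCO2Na, Tris-HCl buffer pH 7.5, 30 °C
Reagents that add atoms: none
Why: This is an asymmetric bioreduction of an activated C=C bond in which the reduced flavin delivers hydride to the =CH2 carbon and an active-site tyrosine protonates Cα from the opposite face, which for this acrylate gives the (R)-ester in >99% ee and sets the centre that becomes C2.

Step 2
Reactants: 2 methyl (R)-3-hydroxy-2-methylpropanoate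
Product: 3 methyl (S)-3-iodo-2-methylpropanoate
Conditions: I2, PPh3, imidazole, CH2Cl2, 0 °C to rt
Reagents that add atoms: iodine, II
Why: Appel-type iodination (Garegg–Samuelsson conditions) is an SN2 displacement at the primary carbon, so the stereocentre is untouched (the descriptor becomes S only because CH2I outranks CO2Me) and imidazole is too weak a base to cause elimination to methacrylate.

Step 3
Reactants: 3 methyl (S)-3-iodo-2-methylpropanoate; 4 3,4-dimethoxybenzoyl chloride
Product: 6 methyl (R)-4-(3,4-dimethoxyphenyl)-2-methyl-4-oxobutanoate, via organozinc iodide 5 (not isolated)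
Conditions: Zn dust, I2 (5 mol%), DMA, rt; then 4, Pd(PPh3)4 (5 mol%), toluene, rt
Reagents that add atoms: none
Why: Zinc insertion gives a chelate-stabilised β-zincio ester that neither eliminates nor epimerises, and its Negishi-type acylation under zerovalent palladium catalysis stops cleanly at the aryl ketone.

Step 4
Reactants: 6 methyl (R)-4-(3,4-dimethoxyphenyl)-2-methyl-4-oxobutanoate
Product: 7 methyl (R)-3-[2-(3,4-dimethoxyphenyl)-1,3-dithian-2-yl]-2-methylpropanoate
Conditions: HS(CH2)3SH, BF3·OEt2, CH2Cl2, 0 °C to rt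
Reagents that add atoms: propane-1,3-dithiol, SCCCS
Why: Lewis acid-promoted thioketalisation masks the ketone as an acid-stable group that no longer deactivates ring A, while the ester and its α-centre are inert to BF3·OEt2.

Step 5
Reactants: 7 methyl (R)-3-[2-(3,4-dimethoxyphenyl)-1,3-dithian-2-yl]-2-methylpropanoate
Product: 8 (R)-3-[2-(3,4-dimethoxyphenyl)-1,3-dithian-2-yl]-2-methylpropan-1-ol
Conditions: LiAlH4, THF, 0 °C; then H2O
Reagents that add atoms: none
Why: Hydride reduction takes the ester to the primary alcohol, and the thioketal, aryl ethers and stereocentre are all inert to LiAlH4.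

Step 6
Reactants: 8 (R)-3-[2-(3,4-dimethoxyphenyl)-1,3-dithian-2-yl]-2-methylpropan-1-ol
Product: 9 (R)-3-[2-(3,4-dimethoxyphenyl)-1,3-dithian-2-yl]-2-methylpropanal
Conditions: SO3·pyridine, DMSO, Et3N, CH2Cl2, 0 °C
Reagents that add atoms: none
Why: The Parikh–Doering oxidation uses activated DMSO at 0 °C, which leaves the thioketal sulfur unoxidised, cannot over-oxidise, and does not epimerise the α-methyl aldehyde if it is used at once.

Step 7
Reactants: 9 (R)-3-[2-(3,4-dimethoxyphenyl)-1,3-dithian-2-yl]-2-methylpropanal; 10 3,4-dimethoxyphenylmagnesium bromide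
Product: 12 (2R)-1-(3,4-dimethoxyphenyl)-3-[2-(3,4-dimethoxyphenyl)-1,3-dithian-2-yl]-2-methylpropan-1-ol (mixture of C1 epimers), via bromomagnesium alkoxide 11 (not isolated)
Conditions: 10 (1.3 equiv), THF, −78 to 0 °C; then sat. aq. NH4Cl
Reagents that add atoms: none
Why: Grignard 1,2-addition to the aldehyde gives the carbinol as a Felkin–Anh-biased mixture, which does not matter because this centre is ionised in the next step.

Step 8
Reactants: 12 (2R)-1-(3,4-dimethoxyphenyl)-3-[2-(3,4-dimethoxyphenyl)-1,3-dithian-2-yl]-2-methylpropan-1-ol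
Product: 14 (3'R,4'R)-4'-(3,4-dimethoxyphenyl)-6',7'-dimethoxy-3'-methyl-3',4'-dihydro-2'H-spiro[1,3-dithiane-2,1'-naphthalene] (aryl and methyl trans), via benzylic cation 13 (not isolated)
Conditions: CF3CO2H (10 equiv), CH2Cl2, −20 to 0 °C
Reagents that add atoms: none
Why: In this intramolecular Friedel–Crafts alkylation ring A attacks the alkoxy-stabilised cation para to a methoxy group through a chair-like transition state in which allylic 1,3-strain holds C2–H in the cation plane and the tether approaches anti to the methyl group, so aryl and methyl end up trans-diequatorial and C1 is set as R by the existing centre.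

Step 9
Reactants: 14 the spiro-dithiane aryltetralin
Product: 15 (3R,4R)-4-(3,4-dimethoxyphenyl)-6,7-dimethoxy-3-methyl-3,4-dihydronaphthalen-1(2H)-one
Conditions: MeI (10 equiv), CaCO3, MeCN/H2O 9:1, 50 °C
Reagents that add atoms: water, O
Why: In this alkylative thioketal hydrolysis S-methylation turns sulfur into a leaving group and the aryl-stabilised thionium ion is hydrolysed, while the buffered, non-oxidising medium spares the electron-rich arenes and both stereocentres.

Step 10
Reactants: 15 (3R,4R)-4-(3,4-dimethoxyphenyl)-6,7-dimethoxy-3-methyl-3,4-dihydronaphthalen-1(2H)-one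
Product: 17 (3S,4R)-4-(3,4-dimethoxyphenyl)-6,7-dimethoxy-2,3-dimethyl-3,4-dihydronaphthalen-1(2H)-one (C2 epimers, mainly 2,3-trans), via lithium enolate 16 (not isolated)
Conditions: LiN(iPr)2 (1.1 equiv), THF, −78 °C; MeI, −78 to −20 °C
Reagents that add atoms: iodomethane, CI
Why: Kinetic enolate alkylation occurs at the only α-position and mainly anti to the neighbouring methyl, the new centre becomes sp2 in step 12 so its ratio is irrelevant, and the two existing centres are not deprotonated (the 3-descriptor changes only through CIP ranking).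

Step 11
Reactants: 17 the 2,3-dimethyltetralone
Product: 18 (3S,4R)-4-(3,4-dimethoxyphenyl)-6,7-dimethoxy-2,3-dimethyl-1,2,3,4-tetrahydronaphthalen-1-ol (mixture at C1 and C2)
Conditions: NaBH4, MeOH/THF, 0 °C to rt
Reagents that add atoms: none
Why: Borohydride 1,2-reduction of the aryl ketone gives the benzylic alcohol, whose carbinol configuration is irrelevant because it is lost on dehydration.

Step 12
Reactants: 18 the tetralol
Product: 19 (1R,2S)-1-(3,4-dimethoxyphenyl)-6,7-dimethoxy-2,3-dimethyl-1,2-dihydronaphthalene (target)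
Conditions: p-TsOH·H2O (5 mol%), toluene, 60 °C
Reagents that add atoms: none
Why: Acid-catalysed E1 dehydration of the methoxy-activated benzylic alcohol can only place the alkene between C3 and C4 (conjugated and trisubstituted), which erases the two undefined centres and leaves C1 (R) and C2 (S) untouched.

## Compound list
1 | methyl 2-(hydroxymethyl)acrylate | C=C(CO)C(=O)OC | starting material
2 | methyl (R)-3-hydroxy-2-methylpropanoate | COC(=O)[C@H](C)CO | intermediate
3 | methyl (S)-3-iodo-2-methylpropanoate | COC(=O)[C@H](C)CI | intermediate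
4 | 3,4-dimethoxybenzoyl chloride | COc1ccc(C(=O)Cl)cc1OC | starting material
5 | [(S)-3-methoxy-2-methyl-3-oxopropyl]zinc iodide | COC(=O)[C@H](C)C[Zn]I | intermediate
6 | methyl (R)-4-(3,4-dimethoxyphenyl)-2-methyl-4-oxobutanoate | COC(=O)[C@H](C)CC(=O)c1ccc(OC)c(OC)c1 | intermediate
7 | methyl (R)-3-[2-(3,4-dimethoxyphenyl)-1,3-dithian-2-yl]-2-methylpropanoate | COC(=O)[C@H](C)CC1(SCCCS1)c1ccc(OC)c(OC)c1 | intermediate
8 | (R)-3-[2-(3,4-dimethoxyphenyl)-1,3-dithian-2-yl]-2-methylpropan-1-ol | OC[C@H](C)CC1(SCCCS1)c1ccc(OC)c(OC)c1 | intermediate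
9 | (R)-3-[2-(3,4-dimethoxyphenyl)-1,3-dithian-2-yl]-2-methylpropanal | O=C[C@H](C)CC1(SCCCS1)c1ccc(OC)c(OC)c1 | intermediate
10 | 3,4-dimethoxyphenylmagnesium bromide | COc1ccc([Mg]Br)cc1OC | starting material
11 | bromomagnesium alkoxide of 12 (carbinol centre undefined) | COc1ccc(C(O[Mg]Br)[C@H](C)CC2(SCCCS2)c2ccc(OC)c(OC)c2)cc1OC | intermediate
12 | (2R)-1-(3,4-dimethoxyphenyl)-3-[2-(3,4-dimethoxyphenyl)-1,3-dithian-2-yl]-2-methylpropan-1-ol (C1 epimers, left undefined) | COc1ccc(C(O)[C@H](C)CC2(SCCCS2)c2ccc(OC)c(OC)c2)cc1OC | intermediate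
13 | 3,4-dimethoxybenzylic cation from 12 (methyl-bearing centre unchanged) | COc1ccc([CH+][C@H](C)CC2(SCCCS2)c2ccc(OC)c(OC)c2)cc1OC | intermediate
14 | (3'R,4'R)-4'-(3,4-dimethoxyphenyl)-6',7'-dimethoxy-3'-methyl-3',4'-dihydro-2'H-spiro[1,3-dithiane-2,1'-naphthalene] | COc1ccc([C@@H]2c3cc(OC)c(OC)cc3C3(SCCCS3)C[C@H]2C)cc1OC | intermediate
15 | (3R,4R)-4-(3,4-dimethoxyphenyl)-6,7-dimethoxy-3-methyl-3,4-dihydronaphthalen-1(2H)-one | COc1ccc([C@@H]2c3cc(OC)c(OC)cc3C(=O)C[C@H]2C)cc1OC | intermediate
16 | lithium enolate of 15 | COc1ccc([C@@H]2c3cc(OC)c(OC)cc3C(O[Li])=C[C@H]2C)cc1OC | intermediate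
17 | (3S,4R)-4-(3,4-dimethoxyphenyl)-6,7-dimethoxy-2,3-dimethyl-3,4-dihydronaphthalen-1(2H)-one (C2 epimers, left undefined) | COc1ccc([C@@H]2c3cc(OC)c(OC)cc3C(=O)C(C)[C@H]2C)cc1OC | intermediate
18 | (3S,4R)-4-(3,4-dimethoxyphenyl)-6,7-dimethoxy-2,3-dimethyl-1,2,3,4-tetrahydronaphthalen-1-ol (C1 and C2 left undefined) | COc1ccc([C@@H]2c3cc(OC)c(OC)cc3C(O)C(C)[C@H]2C)cc1OC | intermediate
19 | (1R,2S)-1-(3,4-dimethoxyphenyl)-6,7-dimethoxy-2,3-dimethyl-1,2-dihydronaphthalene | COc1ccc([C@@H]2c3cc(OC)c(OC)cc3C=C(C)[C@H]2C)cc1OC | target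

## Totals
Total step count: 12. Longest linear sequence: 12 (1 → 19; 4 and 10 are bought).

## Steps most likely to fail

**Step 3 (zinc insertion and Pd acylation).** The insertion may stall. The zinc reagent may also be lost to protonation, or couple sluggishly with the electron-rich acid chloride.

The fallback reverses the polarity and uses acyl-anion chemistry. It sets out from iodide 3 and comes back at alcohol 8, replacing steps 3 to 5. Reduction of 3 with iBu2AlH (CH2Cl2, −78 to 0 °C) gives (S)-3-iodo-2-methylpropan-1-ol F1. Silylation with TBSCl and imidazole then gives (S)-tert-butyl(3-iodo-2-methylpropoxy)dimethylsilane F2. Separately, 3,4-dimethoxybenzaldehyde and propane-1,3-dithiol (BF3·OEt2) give 2-(3,4-dimethoxyphenyl)-1,3-dithiane F3. Treatment with n-BuLi (THF, −30 °C) converts this into 2-lithio-2-(3,4-dimethoxyphenyl)-1,3-dithiane F4. Corey–Seebach alkylation of this anion with the iodide gives tert-butyl{(R)-3-[2-(3,4-dimethoxyphenyl)-1,3-dithian-2-yl]-2-methylpropoxy}dimethylsilane F5, and Bu4NF in THF releases 8.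

**Step 8 (cationic ring closure that sets C1).** Three things can go wrong:
- A dithiane sulfur can trap the cation as a cyclic sulfonium salt.
- The cation can lose the C2 proton to give a styrene, which would erode the ee.
- The trans:cis ratio may turn out lower than expected.

The fallback closes ring B at the other end, forming C4–C4a by acylation. It sets out from organozinc iodide 5 (made from 3 as in step 3) and comes back at tetralone 15, replacing steps 3 to 9.
- Carboxylation of 5 (CO2 1 bar, Ni(acac)2/PCy3 cat., LiCl, then dilute HCl) gives (R)-4-methoxy-3-methyl-4-oxobutanoic acid F6.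
- Excess 10 (3.5 equiv, THF) adds twice to the ester while the carboxylate salt stays inert, giving (R)-4,4-bis(3,4-dimethoxyphenyl)-4-hydroxy-3-methylbutanoic acid F7.
- This lactonises on acidic work-up to (R)-5,5-bis(3,4-dimethoxyphenyl)-4-methyldihydrofuran-2(3H)-one F8.
- Neutral hydrogenolysis of the doubly benzylic C–O bond (H2 4 bar, Pd/C, EtOH, 50 °C) avoids any cation next to the methyl centre and gives (R)-4,4-bis(3,4-dimethoxyphenyl)-3-methylbutanoic acid F9.
- (CF3CO)2O in CH2Cl2 forms (R)-4,4-bis(3,4-dimethoxyphenyl)-3-methylbutanoic trifluoroacetic anhydride F10, which undergoes intramolecular Friedel–Crafts acylation.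

The two aryl groups are diastereotopic. Closure through the conformer that keeps the methyl group and the spectator aryl anti favours trans-15, but this selectivity is estimated from conformational arguments rather than known. The cis isomer is removed by chromatography.

**Step 12 (acid dehydration).** The electron-rich dihydronaphthalene can dimerise, migrate its double bond, or aromatise under acid and air.

The fallback removes the oxygen reductively, with no ionisation. It sets out from ketone 17 and comes back at target 19, replacing steps 11 and 12. KN(SiMe3)2 (THF, −78 °C) gives the potassium enolate of 17 F11. PhNTf2 traps it as (3S,4R)-4-(3,4-dimethoxyphenyl)-6,7-dimethoxy-2,3-dimethyl-3,4-dihydronaphthalen-1-yl trifluoromethanesulfonate F12. Reduction with Pd(OAc)2/PPh3, HCO2H and Et3N (DMF, 60 °C) replaces C–OTf by C–H under neutral to basic conditions.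

## Further compounds
F1 | step 3 | (S)-3-iodo-2-methylpropan-1-ol | OC[C@H](C)CI
F2 | step 3 | (S)-tert-butyl(3-iodo-2-methylpropoxy)dimethylsilane | CC(C)(C)[Si](C)(C)OC[C@H](C)CI
F3 | step 3 | 2-(3,4-dimethoxyphenyl)-1,3-dithiane | COc1ccc(C2SCCCS2)cc1OC
F4 | step 3 | 2-lithio-2-(3,4-dimethoxyphenyl)-1,3-dithiane | COc1ccc(C2([Li])SCCCS2)cc1OC
F5 | step 3 | tert-butyl{(R)-3-[2-(3,4-dimethoxyphenyl)-1,3-dithian-2-yl]-2-methylpropoxy}dimethylsilane | CC(C)(C)[Si](C)(C)OC[C@H](C)CC1(SCCCS1)c1ccc(OC)c(OC)c1
F6 | step 8 | (R)-4-methoxy-3-methyl-4-oxobutanoic acid | COC(=O)[C@H](C)CC(=O)O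
F7 | step 8 | (R)-4,4-bis(3,4-dimethoxyphenyl)-4-hydroxy-3-methylbutanoic acid | OC(c1ccc(OC)c(OC)c1)(c1ccc(OC)c(OC)c1)[C@H](C)CC(=O)O
F8 | step 8 | (R)-5,5-bis(3,4-dimethoxyphenyl)-4-methyldihydrofuran-2(3H)-one | O=C1C[C@@H](C)C(c2ccc(OC)c(OC)c2)(c2ccc(OC)c(OC)c2)O1
F9 | step 8 | (R)-4,4-bis(3,4-dimethoxyphenyl)-3-methylbutanoic acid | COc1ccc(C(c2ccc(OC)c(OC)c2)[C@H](C)CC(=O)O)cc1OC
F10 | step 8 | (R)-4,4-bis(3,4-dimethoxyphenyl)-3-methylbutanoic trifluoroacetic anhydride | COc1ccc(C(c2ccc(OC)c(OC)c2)[C@H](C)CC(=O)OC(=O)C(F)(F)F)cc1OC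
F11 | step 12 | potassium enolate of 17 | COc1ccc([C@@H]2c3cc(OC)c(OC)cc3C(O[K])=C(C)[C@H]2C)cc1OC
F12 | step 12 | (3S,4R)-4-(3,4-dimethoxyphenyl)-6,7-dimethoxy-2,3-dimethyl-3,4-dihydronaphthalen-1-yl trifluoromethanesulfonate | COc1ccc([C@@H]2c3cc(OC)c(OC)cc3C(OS(=O)(=O)C(F)(F)F)=C(C)[C@H]2C)cc1OC
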